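**Retrosynthetic overview**

1. Target 30 ⇐ 29 (fluoride release of the tetronic acid) ⇐ 27 (desilylation, then oxidation of the furyl carbinol). Both rings exist before the union: ring A (butenolide) is closed first, in step 1; ring B (furan) is bought as furan-3-carbaldehyde.
2. Central disconnection: the σ bond between the last CH2 of the three-methylene tether and the methyl-bearing sp2 carbon of the trisubstituted E-alkene nearer ring A ⇒ alkyl pinacol boronate 14 + Z-alkenyl iodide 23. They are joined by a Zweifel olefination (boron-ate 1,2-metallate rearrangement, then anti loss of boron and iodine).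
3. Enabling feature: that alkene carbon carries no hydrogen (CH3, the CH2 tether, =CH) and sits in an isolated CH2–C(CH3)=CH–CH2 unit, several bonds from ring A and ring B and free of heteroatoms. It can therefore be the boron-bearing carbon of an alkenyl boronate, and its E geometry is the stereochemical inverse of an easily made Z-iodide.
4. 14 ⇐ Evans allylation (sets the only stereocentre); fluoride-catalysed vinylogous aldol, then anti dehydration (sets the E-alkylidene on ring A); iridium-catalysed hydroboration (puts boron on the chain end).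
5. 23 ⇐ acetate aldol on furan-3-carbaldehyde; Johnson–Claisen rearrangement (E-trisubstituted alkene); iodo-Wittig olefination (Z-iodide).

Key step: step 17

Remark: the furyl carbinol carbon is made racemic on purpose and is left undefined in the SMILES (epimer mixtures from step 17 on), because step 19 turns it into the ketone carbon. Locants C3–C5 refer to the butenolide ring; C1′ and C2′ are the first two side-chain carbons.

**Route**

Step 1
Reactants: 1 ethyl 2-methyl-3-oxobutanoate
Product: 3 4-hydroxy-3-methylfuran-2(5H)-one (3-methyltetronic acid), via ethyl 4-bromo-2-methyl-3-oxobutanoate 2 (not isolated)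
Conditions: Br2 (1.0 equiv), CHCl3, 0 °C to rt, 16 h; concentrate; neat, 110 °C
Reagents that add atoms: none
Why: α-bromination and HBr-mediated migration of bromine to the terminal methyl give γ-bromo β-keto ester 2, which on heating closes ring A by attack of the ester carbonyl oxygen on the CH2Br carbon (5-exo-tet) with loss of bromoethane, the classical tetronic acid synthesis.

Step 2
Reactants: 3 4-hydroxy-3-methylfuran-2(5H)-one
Product: 4 3-methyl-4-[2-(trimethylsilyl)ethoxy]furan-2(5H)-one
Conditions: Me3SiCH2CH2OH, PPh3, DIAD, THF, 0 °C to rt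
Reagents that add atoms: 2-(trimethylsilyl)ethanol, OCC[Si](C)(C)C
Why: Mitsunobu O-alkylation of the acidic vinylogous acid takes place at the C4 enol oxygen and installs a fluoride-labile ether that should tolerate organolithium, alkoxide, iodine and hydroboration conditions.

Step 3
Reactants: 4 3-methyl-4-[2-(trimethylsilyl)ethoxy]furan-2(5H)-one
Product: 5 trimethyl({3-methyl-4-[2-(trimethylsilyl)ethoxy]furan-2-yl}oxy)silane
Conditions: Me3SiOTf, Et3N, Et2O, 0 °C; decant under argon, use crude
Reagents that add atoms: trimethylsilyl trifluoromethanesulfonate, C[Si](C)(C)OS(=O)(=O)C(F)(F)F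
Why: soft enolisation (silyl triflate and amine) at C5 of the butenolide gives the aromatic 2-silyloxyfuran, the standard nucleophile for vinylogous aldol additions.

Step 4
Reactants: 6 (4R)-4-benzyl-3-propanoyl-1,3-oxazolidin-2-one
Product: 8 (4R)-4-benzyl-3-[(2S)-2-methylpent-4-enoyl]-1,3-oxazolidin-2-one, via sodium Z-enolate 7 (not isolated)
Conditions: NaN(SiMe3)2, THF, −78 °C; allyl iodide, −78 to −40 °C
Reagents that add atoms: allyl iodide, C=CCI
Why: Evans alkylation, in which the chelated Z-enolate is allylated on the face opposite the benzyl group of the auxiliary, sets the (S) methyl-bearing centre that becomes the only stereocentre of the target.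

Step 5
Reactants: 8 (4R)-4-benzyl-3-[(2S)-2-methylpent-4-enoyl]-1,3-oxazolidin-2-one
Product: 9 (2S)-2-methylpent-4-en-1-ol
Conditions: LiBH4, MeOH (1 equiv), Et2O, 0 °C
Reagents that add atoms: none
Why: reductive cleavage of the imide with lithium borohydride releases the primary alcohol without touching the α-stereocentre and returns the auxiliary.

Step 6
Reactants: 9 (2S)-2-methylpent-4-en-1-ol
Product: 10 (2S)-2-methylpent-4-enal
Conditions: Dess–Martin periodinane, NaHCO3, CH2Cl2, 0 °C to rt; filtered solution used at once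
Reagents that add atoms: none
Why: Dess–Martin oxidation under buffered, non-enolising conditions should give the volatile α-chiral aldehyde without epimerisation, and it is used immediately in solution.

Step 7
Reactants: 5 trimethyl({3-methyl-4-[2-(trimethylsilyl)ethoxy]furan-2-yl}oxy)silane; 10 (2S)-2-methylpent-4-enal
Product: 12 (5R)-5-[(1R,2S)-1-hydroxy-2-methylpent-4-en-1-yl]-3-methyl-4-[2-(trimethylsilyl)ethoxy]furan-2(5H)-one, via O-trimethylsilyl aldol adduct 11 (not isolated)
Conditions: Bu4NF (0.1 equiv, anhydrous), THF, −78 °C; then citric acid, MeOH, 0 °C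
Reagents that add atoms: none
Why: fluoride-catalysed vinylogous aldol addition of the silyloxyfuran through an open transition state of the free furanolate is expected to favour the like (5R*,1′R*) relationship between C5 and C1′, opposite to the unlike preference of Lewis acid catalysis; the 2′S centre comes from 10, and the facial sense (the Felkin–Anh isomer is drawn) does not matter because both like isomers give the same alkene in step 8.

Step 8
Reactants: 12 (5R)-5-[(1R,2S)-1-hydroxy-2-methylpent-4-en-1-yl]-3-methyl-4-[2-(trimethylsilyl)ethoxy]furan-2(5H)-one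
Product: 13 (5E)-3-methyl-5-[(2S)-2-methylpent-4-en-1-ylidene]-4-[2-(trimethylsilyl)ethoxy]furan-2(5H)-one
Conditions: PPh3, DIAD (slight excess over PPh3), THF, 0 °C to rt, dark
Reagents that add atoms: none
Why: Mitsunobu-type dehydration, in which the alkoxyphosphonium ion loses C5–H by stereospecific anti elimination, should convert the like adduct into the E-alkylidene butenolide (side chain cis to C4), the less stable geometry that the target requires.

Step 9
Reactants: 13 (5E)-3-methyl-5-[(2S)-2-methylpent-4-en-1-ylidene]-4-[2-(trimethylsilyl)ethoxy]furan-2(5H)-one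
Product: 14 (5E)-3-methyl-5-[(2S)-2-methyl-5-(4,4,5,5-tetramethyl-1,3,2-dioxaborolan-2-yl)pentylidene]-4-[2-(trimethylsilyl)ethoxy]furan-2(5H)-one
Conditions: pinacolborane, [Ir(cod)Cl]2 (1.5 mol%), dppm (3 mol%), CH2Cl2, rt
Reagents that add atoms: pinacolborane, [H]B1OC(C)(C)C(C)(C)O1
Why: iridium-catalysed anti-Markovnikov hydroboration is selective for the monosubstituted terminal alkene and should leave the trisubstituted conjugated alkylidene and the lactone untouched.

Step 10
Reactants: 15 furan-3-carbaldehyde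
Product: 16 ethyl 3-(furan-3-yl)-3-hydroxypropanoate (racemic)
Conditions: LiN(iPr)2, ethyl acetate, THF, −78 °C; then 15, −78 °C
Reagents that add atoms: ethyl acetate, CCOC(C)=O
Why: aldol addition of the lithium enolate of ethyl acetate to the non-enolisable aldehyde; the new carbinol centre is left racemic on purpose because it becomes the ketone carbon in step 19.

Step 11
Reactants: 16 ethyl 3-(furan-3-yl)-3-hydroxypropanoate
Product: 17 ethyl 3-[(tert-butyldimethylsilyl)oxy]-3-(furan-3-yl)propanoate
Conditions: t-BuMe2SiCl, imidazole, DMF, rt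
Reagents that add atoms: tert-butyldimethylsilyl chloride, CC(C)(C)[Si](C)(C)Cl
Why: standard silylation masks the future ketone oxygen as a robust silyl ether and blocks retro-aldol cleavage and dehydration.

Step 12
Reactants: 17 ethyl 3-[(tert-butyldimethylsilyl)oxy]-3-(furan-3-yl)propanoate
Product: 18 3-[(tert-butyldimethylsilyl)oxy]-3-(furan-3-yl)propanal
Conditions: iBu2AlH (1.05 equiv), CH2Cl2, −78 °C; aq. potassium sodium tartrate
Reagents that add atoms: none
Why: partial reduction of the ester at low temperature stops at the aluminium hemiacetal, which releases the aldehyde on work-up.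

Step 13
Reactants: 18 3-[(tert-butyldimethylsilyl)oxy]-3-(furan-3-yl)propanal
Product: 19 1-[(tert-butyldimethylsilyl)oxy]-1-(furan-3-yl)-4-methylpent-4-en-3-ol (diastereomer mixture)
Conditions: CH2=C(CH3)MgBr, THF, −78 to 0 °C
Reagents that add atoms: isopropenylmagnesium bromide, CC(=C)[Mg]Br
Why: Grignard addition to the aldehyde gives the 2-methylallylic alcohol needed for the Claisen step; the new carbinol centre is uncontrolled and is destroyed in step 14.

Step 14
Reactants: 19 1-[(tert-butyldimethylsilyl)oxy]-1-(furan-3-yl)-4-methylpent-4-en-3-ol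
Product: 21 ethyl (4E)-7-[(tert-butyldimethylsilyl)oxy]-7-(furan-3-yl)-4-methylhept-4-enoate, via mixed ketene acetal 20 (not isolated)
Conditions: CH3C(OEt)3, EtCO2H (cat.), 135 °C, EtOH distilled off
Reagents that add atoms: triethyl orthoacetate, CCOC(C)(OCC)OCC
Why: Johnson–Claisen rearrangement, a [3,3] shift through a chair transition state with the large substituent equatorial, should form the trisubstituted alkene with E geometry while adding the two-carbon ester arm.

Step 15
Reactants: 21 ethyl (4E)-7-[(tert-butyldimethylsilyl)oxy]-7-(furan-3-yl)-4-methylhept-4-enoate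
Product: 22 (4E)-7-[(tert-butyldimethylsilyl)oxy]-7-(furan-3-yl)-4-methylhept-4-enal
Conditions: iBu2AlH (1.05 equiv), CH2Cl2, −78 °C; aq. potassium sodium tartrate
Reagents that add atoms: none
Why: low-temperature partial reduction of the ester, as in step 12, gives the aldehyde without touching the alkene, the furan or the silyl ether.

Step 16
Reactants: 22 (4E)-7-[(tert-butyldimethylsilyl)oxy]-7-(furan-3-yl)-4-methylhept-4-enal
Product: 23 tert-butyl{[(3E,7Z)-1-(furan-3-yl)-8-iodo-4-methylnona-3,7-dien-1-yl]oxy}dimethylsilane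
Conditions: EtPPh3+ I−, n-BuLi, THF, rt; I2, −78 °C; NaN(SiMe3)2, −78 °C; then 22, −78 to −20 °C
Reagents that add atoms: ethyltriphenylphosphonium iodide, CC[P+](c1ccccc1)(c1ccccc1)c1ccccc1.[I-]; iodine, II
Why: Stork–Zhao-type Wittig olefination with the α-iodo ethylidene ylide is kinetically Z-selective and places iodine cis to the chain, the geometry that the stereoinvertive key step turns into the E-alkene.

Step 17
Reactants: 14 (5E)-3-methyl-5-[(2S)-2-methyl-5-(4,4,5,5-tetramethyl-1,3,2-dioxaborolan-2-yl)pentylidene]-4-[2-(trimethylsilyl)ethoxy]furan-2(5H)-one; 23 tert-butyl{[(3E,7Z)-1-(furan-3-yl)-8-iodo-4-methylnona-3,7-dien-1-yl]oxy}dimethylsilane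
Product: 27 (5E)-5-[(2S,6E,10E)-13-[(tert-butyldimethylsilyl)oxy]-13-(furan-3-yl)-2,6,10-trimethyltrideca-6,10-dien-1-ylidene]-3-methyl-4-[2-(trimethylsilyl)ethoxy]furan-2(5H)-one, via alkenyllithium 24 (not isolated), via lithium boronate complex 25 (not isolated), via β-iodo boronic ester 26 (not isolated)
Conditions: 23, t-BuLi (2.0 equiv), Et2O, −78 °C; cannulated slowly into 14 (1.1 equiv), THF, −78 °C; I2 (1.2 equiv), THF, −78 °C, dark; NaOMe, MeOH, −78 to 0 °C; aq. Na2S2O3
Reagents that add atoms: none
Why: Zweifel olefination: alkenyllithium 24 (iodine–lithium exchange with retention) adds to the empty p orbital of primary alkyl boronate 14 to give ate complex 25; iodine then attacks the electron-rich alkenyl π bond and, as the iodonium ion opens, the primary alkyl group migrates from boron to the methyl-bearing carbon (1,2-metallate rearrangement), after which methoxide on boron triggers anti elimination of boron and iodine from 26. The closest known reaction type is this same olefination of primary alkyl pinacol boronic esters with α-methyl alkenyllithiums to give trisubstituted alkenes. No ring is closed and no lasting stereocentre is formed (the two centres of 26 are destroyed again); the controlled element is the alkene geometry, fixed by the anti migration and anti elimination, so the Z-iodide should give the E-alkene with the new chain trans to the neighbouring CH2, and both carbinol epimers behave alike. The selectivity needed is chemoselectivity: boron must capture 24 faster than the lactone carbonyl, the γ-hydrogens or the furan do, which slow addition of 24 to a slight excess of 14 at −78 °C should secure, because boron complexation is essentially barrierless while the 4-alkoxybutenolide is a deactivated vinylogous carbonate; iodine must choose the boronate-activated alkene over the other π systems, which its much higher nucleophilicity at −78 °C should ensure. Cold, brief methoxide treatment in the dark is meant to limit alkoxy exchange at C4 and drift of the E-alkylidene.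

Step 18
Reactants: 27 (5E)-5-[(2S,6E,10E)-13-[(tert-butyldimethylsilyl)oxy]-13-(furan-3-yl)-2,6,10-trimethyltrideca-6,10-dien-1-ylidene]-3-methyl-4-[2-(trimethylsilyl)ethoxy]furan-2(5H)-one
Product: 28 (5E)-5-[(2S,6E,10E)-13-(furan-3-yl)-13-hydroxy-2,6,10-trimethyltrideca-6,10-dien-1-ylidene]-3-methyl-4-[2-(trimethylsilyl)ethoxy]furan-2(5H)-one
Conditions: HF·pyridine, pyridine, THF, 0 °C to rt
Reagents that add atoms: none
Why: buffered HF desilylation cleaves the secondary silyl ether, while the carbon-bound trimethylsilylethyl group, which needs naked fluoride for β-elimination, should stay in place.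

Step 19
Reactants: 28 (5E)-5-[(2S,6E,10E)-13-(furan-3-yl)-13-hydroxy-2,6,10-trimethyltrideca-6,10-dien-1-ylidene]-3-methyl-4-[2-(trimethylsilyl)ethoxy]furan-2(5H)-one
Product: 29 (5E)-5-[(2S,6E,10E)-13-(furan-3-yl)-2,6,10-trimethyl-13-oxotrideca-6,10-dien-1-ylidene]-3-methyl-4-[2-(trimethylsilyl)ethoxy]furan-2(5H)-one
Conditions: Dess–Martin periodinane, NaHCO3, CH2Cl2, 0 °C
Reagents that add atoms: none
Why: Dess–Martin oxidation under buffered neutral conditions should form the β,γ-unsaturated furyl ketone without moving the alkene into conjugation.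

Step 20
Reactants: 29 (5E)-5-[(2S,6E,10E)-13-(furan-3-yl)-2,6,10-trimethyl-13-oxotrideca-6,10-dien-1-ylidene]-3-methyl-4-[2-(trimethylsilyl)ethoxy]furan-2(5H)-one
Product: 30 (5E)-5-[(2S,6E,10E)-13-(furan-3-yl)-2,6,10-trimethyl-13-oxotrideca-6,10-dien-1-ylidene]-4-hydroxy-3-methylfuran-2(5H)-one
Conditions: (Me2N)3S+ Me3SiF2− (TASF), DMF, 0 °C; then 0.1 M aq. HCl, 0 °C
Reagents that add atoms: none
Why: fluoride attack at silicon triggers β-elimination of ethene and fluorotrimethylsilane (fluoride-induced fragmentation of a 2-silylethyl ether) and frees the tetronic acid as its weakly basic anion, conditions chosen so that neither the E-alkylidene nor the β,γ-unsaturated ketone should isomerise.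

**Compound list**

1 | ethyl 2-methyl-3-oxobutanoate | CCOC(=O)C(C)C(C)=O | starting material
2 | ethyl 4-bromo-2-methyl-3-oxobutanoate | CCOC(=O)C(C)C(=O)CBr | intermediate
3 | 4-hydroxy-3-methylfuran-2(5H)-one | CC1=C(O)COC1=O | intermediate
4 | 3-methyl-4-[2-(trimethylsilyl)ethoxy]furan-2(5H)-one | CC1=C(OCC[Si](C)(C)C)COC1=O | intermediate
5 | trimethyl({3-methyl-4-[2-(trimethylsilyl)ethoxy]furan-2-yl}oxy)silane | Cc1c(O[Si](C)(C)C)occ1OCC[Si](C)(C)C | intermediate
6 | (4R)-4-benzyl-3-propanoyl-1,3-oxazolidin-2-one | CCC(=O)N1[C@H](Cc2ccccc2)COC1=O | starting material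
7 | sodium (Z)-1-[(4R)-4-benzyl-2-oxo-1,3-oxazolidin-3-yl]prop-1-en-1-olate | C/C=C(\[O-])N1[C@H](Cc2ccccc2)COC1=O.[Na+] | intermediate
8 | (4R)-4-benzyl-3-[(2S)-2-methylpent-4-enoyl]-1,3-oxazolidin-2-one | C=CC[C@H](C)C(=O)N1[C@H](Cc2ccccc2)COC1=O | intermediate
9 | (2S)-2-methylpent-4-en-1-ol | C=CC[C@H](C)CO | intermediate
10 | (2S)-2-methylpent-4-enal | C=CC[C@H](C)C=O | intermediate
11 | (5R)-3-methyl-5-{(1R,2S)-2-methyl-1-[(trimethylsilyl)oxy]pent-4-en-1-yl}-4-[2-(trimethylsilyl)ethoxy]furan-2(5H)-one | CC1=C(OCC[Si](C)(C)C)[C@@H]([C@H](O[Si](C)(C)C)[C@@H](C)CC=C)OC1=O | intermediate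
12 | (5R)-5-[(1R,2S)-1-hydroxy-2-methylpent-4-en-1-yl]-3-methyl-4-[2-(trimethylsilyl)ethoxy]furan-2(5H)-one (like at C5/C1′; the (5S,1′S) like isomer is an equally good substrate) | CC1=C(OCC[Si](C)(C)C)[C@@H]([C@H](O)[C@@H](C)CC=C)OC1=O | intermediate
13 | (5E)-3-methyl-5-[(2S)-2-methylpent-4-en-1-ylidene]-4-[2-(trimethylsilyl)ethoxy]furan-2(5H)-one | CC1=C(OCC[Si](C)(C)C)/C(=C\[C@@H](C)CC=C)OC1=O | intermediate
14 | (5E)-3-methyl-5-[(2S)-2-methyl-5-(4,4,5,5-tetramethyl-1,3,2-dioxaborolan-2-yl)pentylidene]-4-[2-(trimethylsilyl)ethoxy]furan-2(5H)-one | CC1=C(OCC[Si](C)(C)C)/C(=C\[C@@H](C)CCCB2OC(C)(C)C(C)(C)O2)OC1=O | intermediate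
15 | furan-3-carbaldehyde | O=Cc1ccoc1 | starting material
16 | ethyl 3-(furan-3-yl)-3-hydroxypropanoate (racemic) | CCOC(=O)CC(O)c1ccoc1 | intermediate
17 | ethyl 3-[(tert-butyldimethylsilyl)oxy]-3-(furan-3-yl)propanoate | CCOC(=O)CC(O[Si](C)(C)C(C)(C)C)c1ccoc1 | intermediate
18 | 3-[(tert-butyldimethylsilyl)oxy]-3-(furan-3-yl)propanal | O=CCC(O[Si](C)(C)C(C)(C)C)c1ccoc1 | intermediate
19 | 1-[(tert-butyldimethylsilyl)oxy]-1-(furan-3-yl)-4-methylpent-4-en-3-ol (diastereomer mixture) | CC(=C)C(O)CC(O[Si](C)(C)C(C)(C)C)c1ccoc1 | intermediate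
20 | tert-butyl{[3-(1-ethoxyethenyloxy)-1-(furan-3-yl)-4-methylpent-4-en-1-yl]oxy}dimethylsilane | C=C(OCC)OC(CC(O[Si](C)(C)C(C)(C)C)c1ccoc1)C(C)=C | intermediate
21 | ethyl (4E)-7-[(tert-butyldimethylsilyl)oxy]-7-(furan-3-yl)-4-methylhept-4-enoate | CCOC(=O)CC/C(C)=C/CC(O[Si](C)(C)C(C)(C)C)c1ccoc1 | intermediate
22 | (4E)-7-[(tert-butyldimethylsilyl)oxy]-7-(furan-3-yl)-4-methylhept-4-enal | O=CCC/C(C)=C/CC(O[Si](C)(C)C(C)(C)C)c1ccoc1 | intermediate
23 | tert-butyl{[(3E,7Z)-1-(furan-3-yl)-8-iodo-4-methylnona-3,7-dien-1-yl]oxy}dimethylsilane | I/C(C)=C\CC/C(C)=C/CC(O[Si](C)(C)C(C)(C)C)c1ccoc1 | intermediate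
24 | alkenyllithium from 23, lithium in place of iodine and cis to the chain CH2 (geometry of 23 retained) | [Li]/C(C)=C\CC/C(C)=C/CC(O[Si](C)(C)C(C)(C)C)c1ccoc1 | intermediate
25 | lithium boronate complex of 14 and 24: tetracoordinate boron carrying the pinacolato group, the primary alkyl chain of 14 and the alkenyl group of 24 (boron cis to the chain CH2) | CC1=C(OCC[Si](C)(C)C)/C(=C\[C@@H](C)CCC[B-]2(OC(C)(C)C(C)(C)O2)/C(C)=C\CC/C(C)=C/CC(O[Si](C)(C)C(C)(C)C)c2ccoc2)OC1=O.[Li+] | intermediate
26 | (5E)-5-[(2S,6R*,7R*,10E)-13-[(tert-butyldimethylsilyl)oxy]-13-(furan-3-yl)-7-iodo-2,6,10-trimethyl-6-(4,4,5,5-tetramethyl-1,3,2-dioxaborolan-2-yl)tridec-10-en-1-ylidene]-3-methyl-4-[2-(trimethylsilyl)ethoxy]furan-2(5H)-one (like pair at the boron- and iodine-bearing carbons, both enantiomeric senses, so these two centres are left open in the SMILES) | CC1=C(OCC[Si](C)(C)C)/C(=C\[C@@H](C)CCCC(C)(B2OC(C)(C)C(C)(C)O2)C(I)CC/C(C)=C/CC(O[Si](C)(C)C(C)(C)C)c2ccoc2)OC1=O | intermediate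
27 | (5E)-5-[(2S,6E,10E)-13-[(tert-butyldimethylsilyl)oxy]-13-(furan-3-yl)-2,6,10-trimethyltrideca-6,10-dien-1-ylidene]-3-methyl-4-[2-(trimethylsilyl)ethoxy]furan-2(5H)-one | CC1=C(OCC[Si](C)(C)C)/C(=C\[C@@H](C)CCC/C(C)=C/CC/C(C)=C/CC(O[Si](C)(C)C(C)(C)C)c2ccoc2)OC1=O | intermediate
28 | (5E)-5-[(2S,6E,10E)-13-(furan-3-yl)-13-hydroxy-2,6,10-trimethyltrideca-6,10-dien-1-ylidene]-3-methyl-4-[2-(trimethylsilyl)ethoxy]furan-2(5H)-one | CC1=C(OCC[Si](C)(C)C)/C(=C\[C@@H](C)CCC/C(C)=C/CC/C(C)=C/CC(O)c2ccoc2)OC1=O | intermediate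
29 | (5E)-5-[(2S,6E,10E)-13-(furan-3-yl)-2,6,10-trimethyl-13-oxotrideca-6,10-dien-1-ylidene]-3-methyl-4-[2-(trimethylsilyl)ethoxy]furan-2(5H)-one | CC1=C(OCC[Si](C)(C)C)/C(=C\[C@@H](C)CCC/C(C)=C/CC/C(C)=C/CC(=O)c2ccoc2)OC1=O | intermediate
30 | (5E)-5-[(2S,6E,10E)-13-(furan-3-yl)-2,6,10-trimethyl-13-oxotrideca-6,10-dien-1-ylidene]-4-hydroxy-3-methylfuran-2(5H)-one | CC1=C(O)/C(=C\[C@@H](C)CCC/C(C)=C/CC/C(C)=C/CC(=O)c2ccoc2)OC1=O | target

**Step count and risks**

Total step count: 20.
Longest linear sequence: 11 steps (15 to 30 through steps 10–17 and 18–20).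

Steps most likely to fail:

1. Step 17. What may go wrong: the alkenyllithium may add to, or deprotonate, the alkoxybutenolide before boron captures it, and iodine or methoxide may erode the E-alkylidene geometry or exchange the ether at C4. The fallback sets out from 13 and 22 and comes back at 27. Ramirez olefination of 22 (CBr4, PPh3, Et3N, CH2Cl2, 0 °C) gives tert-butyl{[(3E)-8,8-dibromo-1-(furan-3-yl)-4-methylocta-3,7-dien-1-yl]oxy}dimethylsilane F1. Hydroboration of 13 with 9-BBN in THF gives (5E)-5-[(2S)-5-(9-borabicyclo[3.3.1]nonan-9-yl)-2-methylpentylidene]-3-methyl-4-[2-(trimethylsilyl)ethoxy]furan-2(5H)-one F2, used in solution. Suzuki–Miyaura coupling of the two (Pd(dppf)Cl2, AsPh3, Cs2CO3, DMF/THF/H2O, rt) should take place only at the bromine trans to the chain and give (5E)-5-[(2S,6Z,10E)-6-bromo-13-[(tert-butyldimethylsilyl)oxy]-13-(furan-3-yl)-2,10-dimethyltrideca-6,10-dien-1-ylidene]-3-methyl-4-[2-(trimethylsilyl)ethoxy]furan-2(5H)-one F3. Negishi methylation with retention (Me2Zn, Pd(P(t-Bu)3)2, THF, rt) then gives 27 without any organolithium, iodine or alkoxide meeting the butenolide.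

2. Step 7. What may go wrong: poor like/unlike selectivity in the fluoride-catalysed addition, or stalling of the silyl transfer; unlike adduct would end as Z-alkylidene after the anti elimination of step 8. The fallback sets out from 5 and 10 and comes back at 13. A Lewis-acid vinylogous Mukaiyama aldol (BF3·OEt2, CH2Cl2, −78 °C), which is unlike-selective, gives (5S)-5-[(1R,2S)-1-hydroxy-2-methylpent-4-en-1-yl]-3-methyl-4-[2-(trimethylsilyl)ethoxy]furan-2(5H)-one F4. A syn-selective dehydration with EDC·HCl and CuCl2 (cyclic elimination through the O-alkylisourea) should then convert this diastereomer into the same E-alkylidene 13.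

3. Step 20. What may go wrong: fluoride acting as a base may move the β,γ-alkene into conjugation with the furyl ketone, or the ether cleavage may stall. The fallback sets out from 27 and comes back at 30. Both silicon groups are removed first with Bu4NF (THF, 0 °C to rt, acidic work-up), while no ketone is present, to give (5E)-5-[(2S,6E,10E)-13-(furan-3-yl)-13-hydroxy-2,6,10-trimethyltrideca-6,10-dien-1-ylidene]-4-hydroxy-3-methylfuran-2(5H)-one F5. The heteroaryl carbinol is then oxidised chemoselectively with MnO2 in CH2Cl2 at rt to give 30, so the ketone never meets fluoride.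

**Further compounds**

F1 | step 17 | tert-butyl{[(3E)-8,8-dibromo-1-(furan-3-yl)-4-methylocta-3,7-dien-1-yl]oxy}dimethylsilane | BrC(Br)=CCC/C(C)=C/CC(O[Si](C)(C)C(C)(C)C)c1ccoc1
F2 | step 17 | (5E)-5-[(2S)-5-(9-borabicyclo[3.3.1]nonan-9-yl)-2-methylpentylidene]-3-methyl-4-[2-(trimethylsilyl)ethoxy]furan-2(5H)-one | CC1=C(OCC[Si](C)(C)C)/C(=C\[C@@H](C)CCCB2C3CCCC2CCC3)OC1=O
F3 | step 17 | (5E)-5-[(2S,6Z,10E)-6-bromo-13-[(tert-butyldimethylsilyl)oxy]-13-(furan-3-yl)-2,10-dimethyltrideca-6,10-dien-1-ylidene]-3-methyl-4-[2-(trimethylsilyl)ethoxy]furan-2(5H)-one | CC1=C(OCC[Si](C)(C)C)/C(=C\[C@@H](C)CCC/C(Br)=C/CC/C(C)=C/CC(O[Si](C)(C)C(C)(C)C)c2ccoc2)OC1=O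
F4 | step 7 | (5S)-5-[(1R,2S)-1-hydroxy-2-methylpent-4-en-1-yl]-3-methyl-4-[2-(trimethylsilyl)ethoxy]furan-2(5H)-one | CC1=C(OCC[Si](C)(C)C)[C@H]([C@H](O)[C@@H](C)CC=C)OC1=O
F5 | step 20 | (5E)-5-[(2S,6E,10E)-13-(furan-3-yl)-13-hydroxy-2,6,10-trimethyltrideca-6,10-dien-1-ylidene]-4-hydroxy-3-methylfuran-2(5H)-one | CC1=C(O)/C(=C\[C@@H](C)CCC/C(C)=C/CC/C(C)=C/CC(O)c2ccoc2)OC1=O
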